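**Retrosynthetic overview**

- The strategy rests on C2 of the ring A dihydrofuran and C2' of the ring B dihydrofuran. Each is an sp3 carbon bonded to the ring oxygen and carries the same 4-hydroxyphenyl group trans to the aryl group on C3 or C3'. Both C2–aryl bonds are therefore cut together, giving a 2,2'-dicarboxylic acid and 4-iodoanisole (two-fold nickel–photoredox decarboxylative arylation).
- The diacid comes from two (4+1) annulations of ortho-quinone methides with tert-butyl-ester ammonium ylides that carry a cinchona alkaloid as chiral leaving group. Ring B is made first (quinidine salt), its aryl iodide is joined as the magnesium reagent to a ring A salicylaldehyde, then ring A is made (quinine salt); the two rings have opposite local configuration, so each needs its own reagent.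
- The ring A C4 carbon is a bromide during the union, because an ester there would lactonise with the new carbinol. It becomes the methyl ester before the key step, and afterwards goes through aldehyde and alkyne to the Z-stilbene (Sonogashira coupling with the same 4-iodoanisole, semihydrogenation); BBr3 then frees the seven phenols.
- Ring order: ring B dihydrofuran (step 4), ring A dihydrofuran (step 10); the key step closes no ring and sets C2 and C2'.

Key step: step 13

Remark: the facial sense of each cinchona ammonium ylide (quinidine-derived for the 2R,3R ring B, quinine-derived for the 2S,3S ring A) is assumed from the known annulation of simpler 2-(aryl(tosyl)methyl)phenols; should the first annulation show the opposite sense, the two salts would exchange places.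

**Route**

Step 1
Reactants: 1 2-hydroxy-5-iodo-3-methoxybenzaldehyde; 2 1-bromo-3,5-dimethoxybenzene
Product: 4 2-[(3,5-dimethoxyphenyl)(hydroxy)methyl]-4-iodo-6-methoxyphenol (racemic), via 3,5-dimethoxyphenylmagnesium bromide 3 (not isolated)
Conditions: 2 (2.5 equiv), Mg, THF, reflux; then 1, THF, −20 → 0 °C; aq. NH4Cl
Reagents that add atoms: none
Why: Grignard addition of the arylmagnesium bromide to the aldehyde of the magnesium phenoxide (one equivalent of reagent is spent on the phenol) should give the ortho-hydroxybenzhydrol, the aryl iodide being inert to an aryl Grignard reagent at this temperature and the racemic carbinol centre being erased in step 4.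

Step 2
Reactants: 4 2-[(3,5-dimethoxyphenyl)(hydroxy)methyl]-4-iodo-6-methoxyphenol
Product: 5 2-[(3,5-dimethoxyphenyl)(4-methylbenzenesulfonyl)methyl]-4-iodo-6-methoxyphenol (racemic)
Conditions: TolSO2Na (2.0 equiv), TsOH·H2O (1.5 equiv), CH2Cl2, rt
Reagents that add atoms: sodium p-toluenesulfinate, Cc1ccc(S(=O)[O-])cc1.[Na+]
Why: Acid-promoted ionisation of the ortho-hydroxybenzhydrol to the benzylic cation and capture by sulfinate at sulfur (SN1 substitution) should give the stable sulfone from which base later releases the quinone methide.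

Step 3
Reactants: 6 quinidine; 7 tert-butyl bromoacetate
Product: 8 N-(2-tert-butoxy-2-oxoethyl)quinidinium bromide (alkylated at the quinuclidine nitrogen)
Conditions: THF, rt; filtration
Reagents that add atoms: none
Why: Menshutkin quaternisation of the more nucleophilic quinuclidine nitrogen by the alpha-bromo ester should give the crystalline ammonium salt in which the alkaloid later acts as a chiral leaving group.

Step 4
Reactants: 5 2-[(3,5-dimethoxyphenyl)(4-methylbenzenesulfonyl)methyl]-4-iodo-6-methoxyphenol; 8 N-(2-tert-butoxy-2-oxoethyl)quinidinium bromide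
Product: 10 tert-butyl (2R,3R)-3-(3,5-dimethoxyphenyl)-5-iodo-7-methoxy-2,3-dihydro-1-benzofuran-2-carboxylate, via ring B ortho-quinone methide 9 (not isolated)
Conditions: 8 (1.5 equiv), Cs2CO3 (3 equiv), CH2Cl2, 0 °C → rt
Reagents that add atoms: none
Why: In this (4+1) annulation of an ammonium ylide with an ortho-quinone methide, Cs2CO3 eliminates sulfinate from 5 and deprotonates 8, the ester-stabilised ylide adds to the methide carbon and the phenoxide displaces quinidine in a 5-exo-tet closure of ring B, the chiral ammonium group choosing the face of the quinone methide and so setting C3 while the anti betaine closes to the trans C2 ester.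

Step 5
Reactants: 2 1-bromo-3,5-dimethoxybenzene
Product: 11 2-bromo-4,6-dimethoxybenzaldehyde
Conditions: POCl3, DMF, 0 → 90 °C; then aq. NaOAc
Reagents that add atoms: N,N-dimethylformamide, CN(C)C=O; water, O
Why: Vilsmeier–Haack formylation should attack the ring carbon para to one methoxy group and ortho to the other in preference to the more crowded carbon between the two methoxy groups, and any 4-bromo-2,6-dimethoxy isomer would be removed by crystallisation.

Step 6
Reactants: 11 2-bromo-4,6-dimethoxybenzaldehyde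
Product: 12 2-bromo-6-hydroxy-4-methoxybenzaldehyde
Conditions: BCl3 (1.2 equiv), CH2Cl2, −78 → 0 °C; then aq. HCl
Reagents that add atoms: none
Why: Chelation of boron between the aldehyde oxygen and the ortho methoxy oxygen directs cleavage to that methyl ether alone (chelation-controlled ortho demethylation), leaving the para methoxy group.

Step 7
Reactants: 10 tert-butyl (2R,3R)-3-(3,5-dimethoxyphenyl)-5-iodo-7-methoxy-2,3-dihydro-1-benzofuran-2-carboxylate; 12 2-bromo-6-hydroxy-4-methoxybenzaldehyde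
Product: 14 tert-butyl (2R,3R)-5-[(2-bromo-6-hydroxy-4-methoxyphenyl)(hydroxy)methyl]-3-(3,5-dimethoxyphenyl)-7-methoxy-2,3-dihydro-1-benzofuran-2-carboxylate (mixture of carbinol epimers), via arylmagnesium chloride 13 (not isolated)
Conditions: 10, iPrMgCl·LiCl (1.05 equiv), THF, −20 °C; then 12 (1.3 equiv) pretreated with iPrMgCl (1.3 equiv) in THF, −20 → 0 °C; aq. NH4Cl
Reagents that add atoms: none
Why: Iodine–magnesium exchange at −20 °C is faster than attack on the hindered tert-butyl ester, and the arylmagnesium chloride then adds to the aldehyde of the preformed magnesium phenoxide of 12 (Grignard addition) without touching the aryl bromide, the unselective carbinol centre being erased in step 10.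

Step 8
Reactants: 14 tert-butyl (2R,3R)-5-[(2-bromo-6-hydroxy-4-methoxyphenyl)(hydroxy)methyl]-3-(3,5-dimethoxyphenyl)-7-methoxy-2,3-dihydro-1-benzofuran-2-carboxylate
Product: 15 tert-butyl (2R,3R)-5-[(2-bromo-6-hydroxy-4-methoxyphenyl)(4-methylbenzenesulfonyl)methyl]-3-(3,5-dimethoxyphenyl)-7-methoxy-2,3-dihydro-1-benzofuran-2-carboxylate (mixture of epimers at the sulfonyl carbon)
Conditions: TolSO2Na (2.0 equiv), TsOH·H2O (1.5 equiv), CH2Cl2, 0 °C → rt
Reagents that add atoms: sodium p-toluenesulfinate, Cc1ccc(S(=O)[O-])cc1.[Na+]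
Why: The carbinol carbon is flanked by an ortho-hydroxy, para-methoxy aryl group and a para-alkoxy aryl group, so it ionises under the weakly acidic sulfinic acid medium (SN1 substitution by sulfinate at sulfur) under which the tert-butyl ester should survive.

Step 9
Reactants: 16 quinine; 7 tert-butyl bromoacetate
Product: 17 N-(2-tert-butoxy-2-oxoethyl)quininium bromide (alkylated at the quinuclidine nitrogen)
Conditions: THF, rt; filtration
Reagents that add atoms: none
Why: Menshutkin quaternisation as in step 3 should give the pseudoenantiomeric ammonium salt needed for the opposite local configuration of ring A.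

Step 10
Reactants: 15 tert-butyl (2R,3R)-5-[(2-bromo-6-hydroxy-4-methoxyphenyl)(4-methylbenzenesulfonyl)methyl]-3-(3,5-dimethoxyphenyl)-7-methoxy-2,3-dihydro-1-benzofuran-2-carboxylate; 17 N-(2-tert-butoxy-2-oxoethyl)quininium bromide
Product: 19 tert-butyl (2S,3S)-4-bromo-3-[(2R,3R)-2-(tert-butoxycarbonyl)-3-(3,5-dimethoxyphenyl)-7-methoxy-2,3-dihydro-1-benzofuran-5-yl]-6-methoxy-2,3-dihydro-1-benzofuran-2-carboxylate, via ring A ortho-quinone methide 18 (not isolated)
Conditions: 17 (1.5 equiv), Cs2CO3 (3 equiv), CH2Cl2, 0 °C → rt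
Reagents that add atoms: none
Why: The same (4+1) annulation of an ammonium ylide with an ortho-quinone methide closes ring A by conjugate addition and 5-exo-tet displacement of quinine, the quinine-derived ylide setting C3 by reagent control (the ring B stereocentres are too remote to bias the methide faces) and the anti betaine giving the trans C2 ester.

Step 11
Reactants: 19 tert-butyl (2S,3S)-4-bromo-3-[(2R,3R)-2-(tert-butoxycarbonyl)-3-(3,5-dimethoxyphenyl)-7-methoxy-2,3-dihydro-1-benzofuran-5-yl]-6-methoxy-2,3-dihydro-1-benzofuran-2-carboxylate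
Product: 20 2-tert-butyl 4-methyl (2S,3S)-3-[(2R,3R)-2-(tert-butoxycarbonyl)-3-(3,5-dimethoxyphenyl)-7-methoxy-2,3-dihydro-1-benzofuran-5-yl]-6-methoxy-2,3-dihydro-1-benzofuran-2,4-dicarboxylate
Conditions: Pd(OAc)2 (5 mol %), Xantphos (10 mol %), CO (1 atm), MeOH, Et3N, toluene, 80 °C
Reagents that add atoms: carbon monoxide, [C-]#[O+]; methanol, CO
Why: Palladium-catalysed methoxycarbonylation of the aryl bromide (oxidative addition to zerovalent palladium, CO insertion, methanolysis of the acylpalladium) tolerates ortho substitution with a wide-bite-angle diphosphine and leaves the tert-butyl esters and all stereocentres untouched.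

Step 12
Reactants: 20 2-tert-butyl 4-methyl (2S,3S)-3-[(2R,3R)-2-(tert-butoxycarbonyl)-3-(3,5-dimethoxyphenyl)-7-methoxy-2,3-dihydro-1-benzofuran-5-yl]-6-methoxy-2,3-dihydro-1-benzofuran-2,4-dicarboxylate
Product: 21 (2S,3S)-3-[(2R,3R)-2-carboxy-3-(3,5-dimethoxyphenyl)-7-methoxy-2,3-dihydro-1-benzofuran-5-yl]-6-methoxy-4-(methoxycarbonyl)-2,3-dihydro-1-benzofuran-2-carboxylic acid
Conditions: CF3CO2H/CH2Cl2 (1:3), Et3SiH (5 equiv), 0 °C → rt
Reagents that add atoms: none
Why: Acidolysis of the two tert-butyl esters through the tert-butyl cation, which the silane reduces before it can alkylate the dimethoxyaryl rings, should free both acids while the methyl ester and the aryl methyl ethers are stable.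

Step 13
Reactants: 21 (2S,3S)-3-[(2R,3R)-2-carboxy-3-(3,5-dimethoxyphenyl)-7-methoxy-2,3-dihydro-1-benzofuran-5-yl]-6-methoxy-4-(methoxycarbonyl)-2,3-dihydro-1-benzofuran-2-carboxylic acid; 22 4-iodoanisole
Product: 25 methyl (2S,3S)-3-[(2R,3R)-3-(3,5-dimethoxyphenyl)-7-methoxy-2-(4-methoxyphenyl)-2,3-dihydro-1-benzofuran-5-yl]-6-methoxy-2-(4-methoxyphenyl)-2,3-dihydro-1-benzofuran-4-carboxylate, via ring A monoarylated acid 23 (not isolated), via ring B monoarylated acid 24 (not isolated)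
Conditions: 22 (4 equiv), Ir[dF(CF3)ppy]2(dtbbpy)PF6 (2 mol %), NiCl2(dme) (20 mol %), dtbbpy (30 mol %), Cs2CO3 (3 equiv), DMF, blue LEDs (450 nm), 25 °C
Reagents that add atoms: none
Why: Blue-light excitation of the trivalent iridium complex gives an oxidant that takes one electron from each cesium carboxylate of 21, CO2 is lost and an alpha-aryloxy radical forms at C2 or C2'; zerovalent nickel ligated by dtbbpy adds oxidatively to 4-iodoanisole, the divalent arylnickel iodide captures the radical, reductive elimination from trivalent nickel forms the C2–aryl bond, and the reduced iridium complex returns monovalent nickel to the zerovalent state. The closest known reaction type is the nickel–photoredox decarboxylative arylation of alpha-oxy carboxylic acids with aryl halides, used here at two like and remote sites that should react independently through the monoacids 23 and 24. No ring is closed. The new stereocentres C2 and C2' are set by substrate control: each C2 radical is planar, so the configuration of the acid is lost, and the arylnickel species is met on the face away from the aryl group on the adjacent C3 or C3', which should give the trans,trans product. The step needs this trans selectivity, secured by the C3 and C3' aryl groups, and chemoselectivity for the two carboxylates, secured because the methyl ester and the aryl methyl ethers are neither ionisable nor oxidised by the excited catalyst and 21 holds no carbon–halogen bond.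

Step 14
Reactants: 25 methyl (2S,3S)-3-[(2R,3R)-3-(3,5-dimethoxyphenyl)-7-methoxy-2-(4-methoxyphenyl)-2,3-dihydro-1-benzofuran-5-yl]-6-methoxy-2-(4-methoxyphenyl)-2,3-dihydro-1-benzofuran-4-carboxylate
Product: 26 [(2S,3S)-3-[(2R,3R)-3-(3,5-dimethoxyphenyl)-7-methoxy-2-(4-methoxyphenyl)-2,3-dihydro-1-benzofuran-5-yl]-6-methoxy-2-(4-methoxyphenyl)-2,3-dihydro-1-benzofuran-4-yl]methanol
Conditions: iBu2AlH (3 equiv), CH2Cl2, −78 → 0 °C; aq. potassium sodium tartrate
Reagents that add atoms: none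
Why: Hydride reduction of the aryl methyl ester, now the only carbonyl group, should give the benzylic alcohol without touching the ethers or the stereocentres.

Step 15
Reactants: 26 [(2S,3S)-3-[(2R,3R)-3-(3,5-dimethoxyphenyl)-7-methoxy-2-(4-methoxyphenyl)-2,3-dihydro-1-benzofuran-5-yl]-6-methoxy-2-(4-methoxyphenyl)-2,3-dihydro-1-benzofuran-4-yl]methanol
Product: 27 (2S,3S)-3-[(2R,3R)-3-(3,5-dimethoxyphenyl)-7-methoxy-2-(4-methoxyphenyl)-2,3-dihydro-1-benzofuran-5-yl]-6-methoxy-2-(4-methoxyphenyl)-2,3-dihydro-1-benzofuran-4-carbaldehyde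
Conditions: Dess–Martin periodinane, CH2Cl2, rt
Reagents that add atoms: none
Why: Dess–Martin oxidation of the hindered primary benzylic alcohol stops at the aldehyde under near-neutral conditions.

Step 16
Reactants: 27 (2S,3S)-3-[(2R,3R)-3-(3,5-dimethoxyphenyl)-7-methoxy-2-(4-methoxyphenyl)-2,3-dihydro-1-benzofuran-5-yl]-6-methoxy-2-(4-methoxyphenyl)-2,3-dihydro-1-benzofuran-4-carbaldehyde
Product: 28 (2S,3S)-3-[(2R,3R)-3-(3,5-dimethoxyphenyl)-7-methoxy-2-(4-methoxyphenyl)-2,3-dihydro-1-benzofuran-5-yl]-4-ethynyl-6-methoxy-2-(4-methoxyphenyl)-2,3-dihydro-1-benzofuran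
Conditions: dimethyl (1-diazo-2-oxopropyl)phosphonate, K2CO3, MeOH/THF, rt
Reagents that add atoms: dimethyl (1-diazo-2-oxopropyl)phosphonate, COP(=O)(OC)C(=[N+]=[N-])C(C)=O
Why: Ohira–Bestmann homologation (Seyferth–Gilbert type) of the non-enolisable aryl aldehyde under mild carbonate conditions should give the terminal alkyne by Horner–Wadsworth–Emmons olefination, loss of N2 and 1,2-shift of the vinylidene carbene.

Step 17
Reactants: 28 (2S,3S)-3-[(2R,3R)-3-(3,5-dimethoxyphenyl)-7-methoxy-2-(4-methoxyphenyl)-2,3-dihydro-1-benzofuran-5-yl]-4-ethynyl-6-methoxy-2-(4-methoxyphenyl)-2,3-dihydro-1-benzofuran; 22 4-iodoanisole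
Product: 29 (2S,3S)-3-[(2R,3R)-3-(3,5-dimethoxyphenyl)-7-methoxy-2-(4-methoxyphenyl)-2,3-dihydro-1-benzofuran-5-yl]-6-methoxy-2-(4-methoxyphenyl)-4-[(4-methoxyphenyl)ethynyl]-2,3-dihydro-1-benzofuran
Conditions: 22 (1.5 equiv), Pd(PPh3)2Cl2 (5 mol %), CuI (10 mol %), Et3N, THF, 50 °C
Reagents that add atoms: none
Why: Sonogashira coupling of the terminal alkyne with the aryl iodide (oxidative addition to zerovalent palladium, transmetalation from the copper acetylide, reductive elimination) should give the diarylalkyne.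

Step 18
Reactants: 29 (2S,3S)-3-[(2R,3R)-3-(3,5-dimethoxyphenyl)-7-methoxy-2-(4-methoxyphenyl)-2,3-dihydro-1-benzofuran-5-yl]-6-methoxy-2-(4-methoxyphenyl)-4-[(4-methoxyphenyl)ethynyl]-2,3-dihydro-1-benzofuran
Product: 30 (2S,3S)-3-[(2R,3R)-3-(3,5-dimethoxyphenyl)-7-methoxy-2-(4-methoxyphenyl)-2,3-dihydro-1-benzofuran-5-yl]-6-methoxy-2-(4-methoxyphenyl)-4-[(Z)-2-(4-methoxyphenyl)ethenyl]-2,3-dihydro-1-benzofuran
Conditions: H2 (1 atm), Pd/CaCO3 poisoned with Pb(OAc)2 (Lindlar catalyst), quinoline, EtOAc, rt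
Reagents that add atoms: none
Why: Lindlar semihydrogenation delivers both hydrogens to one face of the alkyne on the poisoned palladium surface, so the Z-stilbene should form and reduction should stop there.

Step 19
Reactants: 30 (2S,3S)-3-[(2R,3R)-3-(3,5-dimethoxyphenyl)-7-methoxy-2-(4-methoxyphenyl)-2,3-dihydro-1-benzofuran-5-yl]-6-methoxy-2-(4-methoxyphenyl)-4-[(Z)-2-(4-methoxyphenyl)ethenyl]-2,3-dihydro-1-benzofuran
Product: 31 (2S,3S)-3-[(2R,3R)-3-(3,5-dihydroxyphenyl)-7-hydroxy-2-(4-hydroxyphenyl)-2,3-dihydro-1-benzofuran-5-yl]-2-(4-hydroxyphenyl)-4-[(Z)-2-(4-hydroxyphenyl)ethenyl]-2,3-dihydro-1-benzofuran-6-ol (CNP0172909.2)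
Conditions: BBr3 (14 equiv), CH2Cl2, −78 → 0 °C; then MeOH, aq. NaHCO3
Reagents that add atoms: none
Why: Lewis-acid demethylation (boron coordinates each ether oxygen and bromide attacks the methyl group) should cleave all seven aryl methyl ethers at low temperature, where the Z-alkene and the trans dihydrofurans are expected to persist.

**Compound list**

1 | 2-hydroxy-5-iodo-3-methoxybenzaldehyde | COc1cc(I)cc(C=O)c1O | starting material
2 | 1-bromo-3,5-dimethoxybenzene | COc1cc(Br)cc(OC)c1 | starting material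
3 | 3,5-dimethoxyphenylmagnesium bromide | COc1cc([Mg]Br)cc(OC)c1 | intermediate
4 | 2-[(3,5-dimethoxyphenyl)(hydroxy)methyl]-4-iodo-6-methoxyphenol (racemic) | COc1cc(I)cc(C(O)c2cc(OC)cc(OC)c2)c1O | intermediate
5 | 2-[(3,5-dimethoxyphenyl)(4-methylbenzenesulfonyl)methyl]-4-iodo-6-methoxyphenol (racemic) | COc1cc(I)cc(C(c2cc(OC)cc(OC)c2)S(=O)(=O)c2ccc(C)cc2)c1O | intermediate
6 | quinidine | COc1ccc2nccc([C@@H]([C@H]3C[C@@H]4CCN3C[C@@H]4C=C)O)c2c1 | starting material
7 | tert-butyl bromoacetate | CC(C)(C)OC(=O)CBr | starting material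
8 | N-(2-tert-butoxy-2-oxoethyl)quinidinium bromide | COc1ccc2nccc([C@@H]([C@H]3C[C@@H]4CC[N@@+]3(CC(=O)OC(C)(C)C)C[C@@H]4C=C)O)c2c1.[Br-] | intermediate
9 | ring B ortho-quinone methide, 6-[(3,5-dimethoxyphenyl)methylidene]-4-iodo-2-methoxycyclohexa-2,4-dien-1-one | COC1=CC(I)=CC(=Cc2cc(OC)cc(OC)c2)C1=O | intermediate
10 | tert-butyl (2R,3R)-3-(3,5-dimethoxyphenyl)-5-iodo-7-methoxy-2,3-dihydro-1-benzofuran-2-carboxylate | Ic1cc(OC)c2c(c1)[C@@H](c1cc(OC)cc(OC)c1)[C@H](C(=O)OC(C)(C)C)O2 | intermediate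
11 | 2-bromo-4,6-dimethoxybenzaldehyde | COc1cc(Br)c(C=O)c(OC)c1 | intermediate
12 | 2-bromo-6-hydroxy-4-methoxybenzaldehyde | COc1cc(O)c(C=O)c(Br)c1 | intermediate
13 | [(2R,3R)-2-(tert-butoxycarbonyl)-3-(3,5-dimethoxyphenyl)-7-methoxy-2,3-dihydro-1-benzofuran-5-yl]magnesium chloride | Cl[Mg]c1cc(OC)c2c(c1)[C@@H](c1cc(OC)cc(OC)c1)[C@H](C(=O)OC(C)(C)C)O2 | intermediate
14 | tert-butyl (2R,3R)-5-[(2-bromo-6-hydroxy-4-methoxyphenyl)(hydroxy)methyl]-3-(3,5-dimethoxyphenyl)-7-methoxy-2,3-dihydro-1-benzofuran-2-carboxylate (mixture of carbinol epimers) | COc1cc(O)c(C(O)c2cc(OC)c3c(c2)[C@@H](c2cc(OC)cc(OC)c2)[C@H](C(=O)OC(C)(C)C)O3)c(Br)c1 | intermediate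
15 | tert-butyl (2R,3R)-5-[(2-bromo-6-hydroxy-4-methoxyphenyl)(4-methylbenzenesulfonyl)methyl]-3-(3,5-dimethoxyphenyl)-7-methoxy-2,3-dihydro-1-benzofuran-2-carboxylate (mixture of epimers at the sulfonyl carbon) | COc1cc(O)c(C(c2cc(OC)c3c(c2)[C@@H](c2cc(OC)cc(OC)c2)[C@H](C(=O)OC(C)(C)C)O3)S(=O)(=O)c2ccc(C)cc2)c(Br)c1 | intermediate
16 | quinine | COc1ccc2nccc([C@H]([C@@H]3C[C@@H]4CCN3C[C@@H]4C=C)O)c2c1 | starting material
17 | N-(2-tert-butoxy-2-oxoethyl)quininium bromide | COc1ccc2nccc([C@H]([C@@H]3C[C@@H]4CC[N@@+]3(CC(=O)OC(C)(C)C)C[C@@H]4C=C)O)c2c1.[Br-] | intermediate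
18 | ring A ortho-quinone methide, tert-butyl (2R,3R)-5-[(2-bromo-4-methoxy-6-oxocyclohexa-2,4-dien-1-ylidene)methyl]-3-(3,5-dimethoxyphenyl)-7-methoxy-2,3-dihydro-1-benzofuran-2-carboxylate | COC1=CC(=O)C(=Cc2cc(OC)c3c(c2)[C@@H](c2cc(OC)cc(OC)c2)[C@H](C(=O)OC(C)(C)C)O3)C(Br)=C1 | intermediate
19 | tert-butyl (2S,3S)-4-bromo-3-[(2R,3R)-2-(tert-butoxycarbonyl)-3-(3,5-dimethoxyphenyl)-7-methoxy-2,3-dihydro-1-benzofuran-5-yl]-6-methoxy-2,3-dihydro-1-benzofuran-2-carboxylate | Brc1cc(OC)cc2c1[C@H](c1cc(OC)c3c(c1)[C@@H](c1cc(OC)cc(OC)c1)[C@H](C(=O)OC(C)(C)C)O3)[C@@H](C(=O)OC(C)(C)C)O2 | intermediate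
20 | 2-tert-butyl 4-methyl (2S,3S)-3-[(2R,3R)-2-(tert-butoxycarbonyl)-3-(3,5-dimethoxyphenyl)-7-methoxy-2,3-dihydro-1-benzofuran-5-yl]-6-methoxy-2,3-dihydro-1-benzofuran-2,4-dicarboxylate | COC(=O)c1cc(OC)cc2c1[C@H](c1cc(OC)c3c(c1)[C@@H](c1cc(OC)cc(OC)c1)[C@H](C(=O)OC(C)(C)C)O3)[C@@H](C(=O)OC(C)(C)C)O2 | intermediate
21 | (2S,3S)-3-[(2R,3R)-2-carboxy-3-(3,5-dimethoxyphenyl)-7-methoxy-2,3-dihydro-1-benzofuran-5-yl]-6-methoxy-4-(methoxycarbonyl)-2,3-dihydro-1-benzofuran-2-carboxylic acid | COC(=O)c1cc(OC)cc2c1[C@H](c1cc(OC)c3c(c1)[C@@H](c1cc(OC)cc(OC)c1)[C@H](C(=O)O)O3)[C@@H](C(=O)O)O2 | intermediate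
22 | 4-iodoanisole | COc1ccc(I)cc1 | starting material
23 | ring A monoarylated acid, (2R,3R)-3-(3,5-dimethoxyphenyl)-7-methoxy-5-[(2S,3S)-6-methoxy-4-(methoxycarbonyl)-2-(4-methoxyphenyl)-2,3-dihydro-1-benzofuran-3-yl]-2,3-dihydro-1-benzofuran-2-carboxylic acid | COC(=O)c1cc(OC)cc2c1[C@H](c1cc(OC)c3c(c1)[C@@H](c1cc(OC)cc(OC)c1)[C@H](C(=O)O)O3)[C@@H](c1ccc(OC)cc1)O2 | intermediate
24 | ring B monoarylated acid, (2S,3S)-3-[(2R,3R)-3-(3,5-dimethoxyphenyl)-7-methoxy-2-(4-methoxyphenyl)-2,3-dihydro-1-benzofuran-5-yl]-6-methoxy-4-(methoxycarbonyl)-2,3-dihydro-1-benzofuran-2-carboxylic acid | COC(=O)c1cc(OC)cc2c1[C@H](c1cc(OC)c3c(c1)[C@@H](c1cc(OC)cc(OC)c1)[C@H](c1ccc(OC)cc1)O3)[C@@H](C(=O)O)O2 | intermediate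
25 | methyl (2S,3S)-3-[(2R,3R)-3-(3,5-dimethoxyphenyl)-7-methoxy-2-(4-methoxyphenyl)-2,3-dihydro-1-benzofuran-5-yl]-6-methoxy-2-(4-methoxyphenyl)-2,3-dihydro-1-benzofuran-4-carboxylate | COC(=O)c1cc(OC)cc2c1[C@H](c1cc(OC)c3c(c1)[C@@H](c1cc(OC)cc(OC)c1)[C@H](c1ccc(OC)cc1)O3)[C@@H](c1ccc(OC)cc1)O2 | intermediate
26 | [(2S,3S)-3-[(2R,3R)-3-(3,5-dimethoxyphenyl)-7-methoxy-2-(4-methoxyphenyl)-2,3-dihydro-1-benzofuran-5-yl]-6-methoxy-2-(4-methoxyphenyl)-2,3-dihydro-1-benzofuran-4-yl]methanol | OCc1cc(OC)cc2c1[C@H](c1cc(OC)c3c(c1)[C@@H](c1cc(OC)cc(OC)c1)[C@H](c1ccc(OC)cc1)O3)[C@@H](c1ccc(OC)cc1)O2 | intermediate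
27 | (2S,3S)-3-[(2R,3R)-3-(3,5-dimethoxyphenyl)-7-methoxy-2-(4-methoxyphenyl)-2,3-dihydro-1-benzofuran-5-yl]-6-methoxy-2-(4-methoxyphenyl)-2,3-dihydro-1-benzofuran-4-carbaldehyde | O=Cc1cc(OC)cc2c1[C@H](c1cc(OC)c3c(c1)[C@@H](c1cc(OC)cc(OC)c1)[C@H](c1ccc(OC)cc1)O3)[C@@H](c1ccc(OC)cc1)O2 | intermediate
28 | (2S,3S)-3-[(2R,3R)-3-(3,5-dimethoxyphenyl)-7-methoxy-2-(4-methoxyphenyl)-2,3-dihydro-1-benzofuran-5-yl]-4-ethynyl-6-methoxy-2-(4-methoxyphenyl)-2,3-dihydro-1-benzofuran | C#Cc1cc(OC)cc2c1[C@H](c1cc(OC)c3c(c1)[C@@H](c1cc(OC)cc(OC)c1)[C@H](c1ccc(OC)cc1)O3)[C@@H](c1ccc(OC)cc1)O2 | intermediate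
29 | (2S,3S)-3-[(2R,3R)-3-(3,5-dimethoxyphenyl)-7-methoxy-2-(4-methoxyphenyl)-2,3-dihydro-1-benzofuran-5-yl]-6-methoxy-2-(4-methoxyphenyl)-4-[(4-methoxyphenyl)ethynyl]-2,3-dihydro-1-benzofuran | COc1ccc(C#Cc2cc(OC)cc3c2[C@H](c2cc(OC)c4c(c2)[C@@H](c2cc(OC)cc(OC)c2)[C@H](c2ccc(OC)cc2)O4)[C@@H](c2ccc(OC)cc2)O3)cc1 | intermediate
30 | (2S,3S)-3-[(2R,3R)-3-(3,5-dimethoxyphenyl)-7-methoxy-2-(4-methoxyphenyl)-2,3-dihydro-1-benzofuran-5-yl]-6-methoxy-2-(4-methoxyphenyl)-4-[(Z)-2-(4-methoxyphenyl)ethenyl]-2,3-dihydro-1-benzofuran | COc1ccc(/C=C\c2cc(OC)cc3c2[C@H](c2cc(OC)c4c(c2)[C@@H](c2cc(OC)cc(OC)c2)[C@H](c2ccc(OC)cc2)O4)[C@@H](c2ccc(OC)cc2)O3)cc1 | intermediate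
31 | (2S,3S)-3-[(2R,3R)-3-(3,5-dihydroxyphenyl)-7-hydroxy-2-(4-hydroxyphenyl)-2,3-dihydro-1-benzofuran-5-yl]-2-(4-hydroxyphenyl)-4-[(Z)-2-(4-hydroxyphenyl)ethenyl]-2,3-dihydro-1-benzofuran-6-ol (CNP0172909.2) | Oc1ccc(/C=C\c2cc(O)cc3c2[C@H](c2cc(O)c4c(c2)[C@@H](c2cc(O)cc(O)c2)[C@H](c2ccc(O)cc2)O4)[C@@H](c2ccc(O)cc2)O3)cc1 | target

**Step count and risks**

Total step count: 19. Longest linear sequence: 15 steps (steps 1, 2, 4, 7, 8 and 10 to 19); steps 3, 5, 6 and 9 are side branches.

Steps most likely to fail: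

- **Step 13.** The electron-rich aryl iodide may add slowly to nickel, so the C2 radicals could be lost to protodecarboxylation or to over-oxidation, the second coupling could stall at a monoacid, and the facial selectivity at either C2 could be poor. The fallback sets out from 21. Both acids would be esterified with N-hydroxyphthalimide (N,N'-diisopropylcarbodiimide, catalytic DMAP, CH2Cl2) to give the bis(1,3-dioxoisoindolin-2-yl) ester of 21 F1. A thermal nickel-catalysed reductive cross-electrophile coupling of this redox-active diester with 22 (NiBr2(dme), dtbbpy, Zn powder, DMA, rt) would then form both C2–aryl bonds without light and return to the route at 25.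

- **Step 19.** Under the Lewis acid the Z-alkene may isomerise, the protonated stilbene may cyclise onto a neighbouring electron-rich ring, or the C2–O bonds may ionise. The fallback sets out from 29. The alkyne, which holds no protonatable stilbene, would be demethylated first with BBr3 in CH2Cl2 to give the heptaphenol (2S,3S)-3-[(2R,3R)-3-(3,5-dihydroxyphenyl)-7-hydroxy-2-(4-hydroxyphenyl)-2,3-dihydro-1-benzofuran-5-yl]-2-(4-hydroxyphenyl)-4-[(4-hydroxyphenyl)ethynyl]-2,3-dihydro-1-benzofuran-6-ol F2. Semihydrogenation of F2 (H2, Pd/CaCO3 poisoned with Pb(OAc)2, quinoline, EtOAc/MeOH) would be the last operation and return to the route at 31.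

- **Step 10.** The bromine beside the methide carbon of 18 crowds the exocyclic alkene and may change its geometry, so the bulky cinchona ylide may add slowly or with poor facial selectivity. The fallback sets out from 15 and gives up reagent control. The small achiral ylide from (2-tert-butoxy-2-oxoethyl)dimethylsulfonium bromide F3 (made from 7 and dimethyl sulfide in acetone) with Cs2CO3 in CH2Cl2 should give the trans annulation on both faces. This would give 19 together with its ring A diastereomer tert-butyl (2R,3R)-4-bromo-3-[(2R,3R)-2-(tert-butoxycarbonyl)-3-(3,5-dimethoxyphenyl)-7-methoxy-2,3-dihydro-1-benzofuran-5-yl]-6-methoxy-2,3-dihydro-1-benzofuran-2-carboxylate F4. The two are diastereomers because ring B is already a single enantiomer, so preparative HPLC would separate them and the route is rejoined at 19.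

**Further compounds**

F1 | step 13 | bis(1,3-dioxoisoindolin-2-yl) ester of 21, 2-(1,3-dioxoisoindolin-2-yl) 4-methyl (2S,3S)-3-[(2R,3R)-3-(3,5-dimethoxyphenyl)-2-[(1,3-dioxoisoindolin-2-yl)oxycarbonyl]-7-methoxy-2,3-dihydro-1-benzofuran-5-yl]-6-methoxy-2,3-dihydro-1-benzofuran-2,4-dicarboxylate | COC(=O)c1cc(OC)cc2c1[C@H](c1cc(OC)c3c(c1)[C@@H](c1cc(OC)cc(OC)c1)[C@H](C(=O)ON1C(=O)c4ccccc4C1=O)O3)[C@@H](C(=O)ON1C(=O)c3ccccc3C1=O)O2
F2 | step 19 | (2S,3S)-3-[(2R,3R)-3-(3,5-dihydroxyphenyl)-7-hydroxy-2-(4-hydroxyphenyl)-2,3-dihydro-1-benzofuran-5-yl]-2-(4-hydroxyphenyl)-4-[(4-hydroxyphenyl)ethynyl]-2,3-dihydro-1-benzofuran-6-ol | Oc1ccc(C#Cc2cc(O)cc3c2[C@H](c2cc(O)c4c(c2)[C@@H](c2cc(O)cc(O)c2)[C@H](c2ccc(O)cc2)O4)[C@@H](c2ccc(O)cc2)O3)cc1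
F3 | step 10 | (2-tert-butoxy-2-oxoethyl)dimethylsulfonium bromide | C[S+](C)CC(=O)OC(C)(C)C.[Br-]
F4 | step 10 | tert-butyl (2R,3R)-4-bromo-3-[(2R,3R)-2-(tert-butoxycarbonyl)-3-(3,5-dimethoxyphenyl)-7-methoxy-2,3-dihydro-1-benzofuran-5-yl]-6-methoxy-2,3-dihydro-1-benzofuran-2-carboxylate | Brc1cc(OC)cc2c1[C@@H](c1cc(OC)c3c(c1)[C@@H](c1cc(OC)cc(OC)c1)[C@H](C(=O)OC(C)(C)C)O3)[C@H](C(=O)OC(C)(C)C)O2
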